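**Strategy.** The 1,4-dioxane ring is disconnected at its C2–C3 bond, the bond joining the methyl-bearing and the aryl-bearing carbon, each of which carries one oxygen (O1, O4) of the benzo ring. Since methyl and aryl are cis, the bond is made as a C2=C3 double bond: an α-aryloxy phosphorus ylide on O1 attacks the 3,4,5-trimethoxybenzoate carbonyl on O4 (intramolecular Wittig olefination of an ester), which closes the 1,4-benzodioxine ring in one operation from an open catechol phosphonium salt/aryl ester. Syn asymmetric hydrogenation of this flat enediol diether then sets both stereocentres together, and the allyl group replaces a bromine placeholder in the last step.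

Key step: step 5

Remark: the target is read as the cis isomer, (2S,3R) in the numbering O1–C2(CH3)–C3(Ar)–O4 with the allyl group at C6; the sense of induction in step 6 cannot be predicted with certainty, so the ligand enantiomer that leads to 12 is to be selected in a small-scale test.

**Step 1**
Reactants: 1 4-bromo-2-methoxyphenol; 2 vinyl acetate
Product: 3 4-bromo-1-(ethenyloxy)-2-methoxybenzene
Conditions: [Ir(cod)Cl]2 (1 mol%), Na2CO3 (0.6 equiv), vinyl acetate (2 equiv), toluene, 100 °C
Reagents that add atoms: vinyl acetate, C=COC(C)=O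
Why: Iridium-catalysed transfer vinylation (vinyl exchange) of a phenol, in which the phenoxide adds to the coordinated vinyl ester and acetate is eliminated; the free OH para to bromine is the only reactive site, so the vinyl group is placed on the oxygen that becomes O1.

**Step 2**
Reactants: 3 4-bromo-1-(ethenyloxy)-2-methoxybenzene
Product: 4 5-bromo-2-(ethenyloxy)phenol
Conditions: NaSEt (2 equiv), DMF, 100 °C; NaH2PO4 (aq), 0 °C; used at once in step 3
Reagents that add atoms: none
Why: Nucleophilic (SN2) demethylation of the aryl methyl ether by ethanethiolate; the basic medium and neutral work-up should preserve the acid-labile vinyl ether, which would otherwise close onto the free phenol to give a 2-methyl-1,3-benzodioxole.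

**Step 3**
Reactants: 4 5-bromo-2-(ethenyloxy)phenol; 5 3,4,5-trimethoxybenzoyl chloride
Product: 6 5-bromo-2-(ethenyloxy)phenyl 3,4,5-trimethoxybenzoate
Conditions: Et3N (1.5 equiv), DMAP (5 mol%), CH2Cl2, 0 °C to rt
Reagents that add atoms: 3,4,5-trimethoxybenzoyl chloride, COc1cc(cc(OC)c1OC)C(Cl)=O
Why: DMAP-catalysed O-acylation of the phenol; because the other oxygen is already a vinyl ether, no acyl migration between the catechol oxygens can scramble the substitution pattern.

**Step 4**
Reactants: 6 5-bromo-2-(ethenyloxy)phenyl 3,4,5-trimethoxybenzoate; 7 triphenylphosphonium bromide (Ph3P·HBr)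
Product: 8 (RS)-{1-[4-bromo-2-(3,4,5-trimethoxybenzoyloxy)phenoxy]ethyl}triphenylphosphonium bromide
Conditions: Ph3P·HBr (1.0 equiv), CH2Cl2, 0 °C to rt
Reagents that add atoms: triphenylphosphonium bromide, [Br-].[PH+](c1ccccc1)(c1ccccc1)c1ccccc1
Why: Markovnikov addition of Ph3P·HBr to an enol ether (protonation at CH2, capture of the oxocarbenium ion by the phosphine) gives the α-aryloxyethyl phosphonium salt; the new stereocentre is racemic and is erased in step 5.

**Step 5**
Reactants: 8 (RS)-{1-[4-bromo-2-(3,4,5-trimethoxybenzoyloxy)phenoxy]ethyl}triphenylphosphonium bromide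
Product: 11 6-bromo-2-methyl-3-(3,4,5-trimethoxyphenyl)-1,4-benzodioxine, via phosphonium ylide 9 (not isolated), via oxaphosphetane 10 (not isolated)
Conditions: KN(SiMe3)2 (1.1 equiv), THF, −78 °C to rt
Reagents that add atoms: none
Why: KN(SiMe3)2 removes the proton α to phosphorus, and the α-aryloxy ylide carbon (future C2) attacks the ester carbonyl carbon (future C3) held close by the ortho-dioxygenated benzene ring, giving the oxaphosphetane that collapses with loss of Ph3P=O to the C2=C3 enediol diether; if the tetrahedral intermediate first expels the phenoxide, that phenoxide should re-add to the new ketone and reach the same oxaphosphetane. The closest known reaction type is the intramolecular Wittig olefination of ester carbonyls used to make benzofurans, indoles and cyclic enol ethers from acyloxy- or acylamino-substituted phosphonium salts. The dioxine ring closes by a 6-exo-trig attack on the exocyclic C=O, and the transient four-membered oxaphosphetane ring closes by O–P bond formation and is lost again. No stereocentre is created: the racemic phosphorus-bearing carbon becomes sp2 and 11 is achiral, so all stereochemistry is left to step 6. The step needs α-deprotonation to win over attack of the base on the aryl ester, and ring closure to win over intermolecular acylation; the non-nucleophilic silylamide at low temperature and the six-membered transition state fixed by the catechol scaffold should secure both, and the aryl bromide is inert.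

**Step 6**
Reactants: 11 6-bromo-2-methyl-3-(3,4,5-trimethoxyphenyl)-1,4-benzodioxine
Product: 12 (2S,3R)-6-bromo-2-methyl-3-(3,4,5-trimethoxyphenyl)-2,3-dihydro-1,4-benzodioxine (cis)
Conditions: H2 (50 bar), [Ir(cod)(L)]B[C6H3(CF3)2]4 (2 mol%; L = 4-tert-butyl-2-[2-(diphenylphosphanyl)phenyl]-4,5-dihydro-1,3-oxazole, tBu-PHOX, enantiomer as selected), CH2Cl2, rt
Reagents that add atoms: none
Why: Iridium-catalysed asymmetric hydrogenation of a tetrasubstituted cyclic olefin delivers both hydrogens from the metal to one face of C2=C3, which fixes the cis relation of methyl and aryl, while the chiral P,N ligand selects the face and so sets C2 (S) and C3 (R) together; the homogeneous catalyst should leave the aryl bromide and the benzylic C–O bond untouched.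

**Step 7**
Reactants: 12 (2S,3R)-6-bromo-2-methyl-3-(3,4,5-trimethoxyphenyl)-2,3-dihydro-1,4-benzodioxine; 13 allyltributylstannane
Product: 14 (2S,3R)-2-methyl-6-(prop-2-en-1-yl)-3-(3,4,5-trimethoxyphenyl)-2,3-dihydro-1,4-benzodioxine
Conditions: Pd(PPh3)4 (5 mol%), allyltributylstannane (1.3 equiv), toluene, 100 °C
Reagents that add atoms: allyltributylstannane, C=CC[Sn](CCCC)(CCCC)CCCC
Why: Migita–Kosugi–Stille coupling of the aryl bromide with the allylstannane installs the allyl group at C6 under neutral conditions that do not touch the two stereocentres.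

**Compound list**
1 | 4-bromo-2-methoxyphenol | COc1cc(Br)ccc1O | starting material
2 | vinyl acetate | C=COC(C)=O | starting material
3 | 4-bromo-1-(ethenyloxy)-2-methoxybenzene | COc1cc(Br)ccc1OC=C | intermediate
4 | 5-bromo-2-(ethenyloxy)phenol | Oc1cc(Br)ccc1OC=C | intermediate
5 | 3,4,5-trimethoxybenzoyl chloride | COc1cc(cc(OC)c1OC)C(Cl)=O | starting material
6 | 5-bromo-2-(ethenyloxy)phenyl 3,4,5-trimethoxybenzoate | C=COc1ccc(Br)cc1OC(=O)c1cc(OC)c(OC)c(OC)c1 | intermediate
7 | triphenylphosphonium bromide (Ph3P·HBr) | [Br-].[PH+](c1ccccc1)(c1ccccc1)c1ccccc1 | starting material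
8 | (RS)-{1-[4-bromo-2-(3,4,5-trimethoxybenzoyloxy)phenoxy]ethyl}triphenylphosphonium bromide | CC(Oc1ccc(Br)cc1OC(=O)c1cc(OC)c(OC)c(OC)c1)[P+](c1ccccc1)(c1ccccc1)c1ccccc1.[Br-] | intermediate
9 | {1-[4-bromo-2-(3,4,5-trimethoxybenzoyloxy)phenoxy]ethylidene}triphenylphosphorane (phosphonium ylide) | CC(Oc1ccc(Br)cc1OC(=O)c1cc(OC)c(OC)c(OC)c1)=P(c1ccccc1)(c1ccccc1)c1ccccc1 | intermediate (not isolated)
10 | oxaphosphetane fused across C2–C3 of the 6-bromo-2,3-dihydro-1,4-benzodioxine ring (P on the methyl-bearing carbon, O on the aryl-bearing carbon) | CC12Oc3ccc(Br)cc3OC1(c1cc(OC)c(OC)c(OC)c1)OP2(c1ccccc1)(c1ccccc1)c1ccccc1 | intermediate (not isolated)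
11 | 6-bromo-2-methyl-3-(3,4,5-trimethoxyphenyl)-1,4-benzodioxine | CC1=C(c2cc(OC)c(OC)c(OC)c2)Oc2cc(Br)ccc2O1 | intermediate
12 | (2S,3R)-6-bromo-2-methyl-3-(3,4,5-trimethoxyphenyl)-2,3-dihydro-1,4-benzodioxine | Brc1ccc2c(c1)O[C@H](c1cc(OC)c(OC)c(OC)c1)[C@H](C)O2 | intermediate
13 | allyltributylstannane | C=CC[Sn](CCCC)(CCCC)CCCC | starting material
14 | (2S,3R)-2-methyl-6-(prop-2-en-1-yl)-3-(3,4,5-trimethoxyphenyl)-2,3-dihydro-1,4-benzodioxine | C=CCc1ccc2c(c1)O[C@H](c1cc(OC)c(OC)c(OC)c1)[C@H](C)O2 | target

**Total step count:** 7
**Longest linear sequence:** 7 steps (from 1)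

**Steps most likely to fail**

1. Step 6 (asymmetric hydrogenation). The two faces of the nearly flat, tetrasubstituted and electron-rich olefin may be poorly discriminated. The acidic cationic iridium hydride may also protonate the enediol diether, which would slow the reaction and erode enantiomeric purity. Fallback, from 11 back to 12: hydrogenation with the achiral complex [Ir(cod)(PCy3)(py)]PF6 (H2, CH2Cl2) should still add both hydrogens syn and give the racemic cis bromide. This is 12 together with its mirror image (2R,3S)-6-bromo-2-methyl-3-(3,4,5-trimethoxyphenyl)-2,3-dihydro-1,4-benzodioxine F1. Preparative chromatography on a chiral stationary phase (SFC, amylose tris(3,5-dimethylphenylcarbamate)) would separate the two and return 12 for step 7.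

2. Step 5 (intramolecular Wittig olefination). The ylide may transfer the acyl group from O to C and stall at an acylated phosphonium phenoxide without extruding Ph3P=O, or the base may cleave the aryl ester. Fallback, from 6 back to 11, forming the same C2–C3 bond by a samarium Barbier-type acyl transfer: dry HCl in Et2O at 0 °C should add to the vinyl ether of 6 and give the α-chloro ether 5-bromo-2-(1-chloroethoxy)phenyl 3,4,5-trimethoxybenzoate F2. SmI2 (2.2 equiv, THF, −78 °C to rt) should reduce the C–Cl bond to an α-aryloxy organosamarium that attacks the neighbouring ester (intramolecular nucleophilic acyl substitution). This gives 2-(4-bromo-2-hydroxyphenoxy)-1-(3,4,5-trimethoxyphenyl)propan-1-one F3, which closes to its cyclic hemiketal 7-bromo-3-methyl-2-(3,4,5-trimethoxyphenyl)-2,3-dihydro-1,4-benzodioxin-2-ol F4. Acid-catalysed cyclodehydration (TsOH, toluene, reflux, water separator) should then give 11.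

3. Step 2 (demethylation). The thiolate may displace the aryl bromide or cleave the methyl ether incompletely, and the free phenol 4 may cyclise onto the vinyl ether during work-up. Fallback, from 3 back to 8, removing the vinyl ether before the methyl ether is cleaved: Ph3P·HBr (CH2Cl2, rt) should convert 3 into [1-(4-bromo-2-methoxyphenoxy)ethyl]triphenylphosphonium bromide F5. BBr3 (CH2Cl2, −78 °C to 0 °C) should then cleave only the methyl ether, because the oxygen next to the phosphonium centre is a poor Lewis base, to give [1-(4-bromo-2-hydroxyphenoxy)ethyl]triphenylphosphonium bromide F6. Acylation of F6 with 5 and pyridine in CH2Cl2 should give 8.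

**Further compounds**
F1 | step 6 | (2R,3S)-6-bromo-2-methyl-3-(3,4,5-trimethoxyphenyl)-2,3-dihydro-1,4-benzodioxine | Brc1ccc2c(c1)O[C@@H](c1cc(OC)c(OC)c(OC)c1)[C@@H](C)O2
F2 | step 5 | 5-bromo-2-(1-chloroethoxy)phenyl 3,4,5-trimethoxybenzoate (racemic) | CC(Cl)Oc1ccc(Br)cc1OC(=O)c1cc(OC)c(OC)c(OC)c1
F3 | step 5 | 2-(4-bromo-2-hydroxyphenoxy)-1-(3,4,5-trimethoxyphenyl)propan-1-one (racemic) | CC(Oc1ccc(Br)cc1O)C(=O)c1cc(OC)c(OC)c(OC)c1
F4 | step 5 | 7-bromo-3-methyl-2-(3,4,5-trimethoxyphenyl)-2,3-dihydro-1,4-benzodioxin-2-ol (hemiketal form of F3) | CC1Oc2ccc(Br)cc2OC1(O)c1cc(OC)c(OC)c(OC)c1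
F5 | step 2 | [1-(4-bromo-2-methoxyphenoxy)ethyl]triphenylphosphonium bromide (racemic) | CC(Oc1ccc(Br)cc1OC)[P+](c1ccccc1)(c1ccccc1)c1ccccc1.[Br-]
F6 | step 2 | [1-(4-bromo-2-hydroxyphenoxy)ethyl]triphenylphosphonium bromide (racemic) | CC(Oc1ccc(Br)cc1O)[P+](c1ccccc1)(c1ccccc1)c1ccccc1.[Br-]
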